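**Retrosynthetic overview**
- Feature: ring A has para oxygens (C1-OH, C4-OH), the aryl ether on C2 next to C1, bromine on C3 and C5, and its only hydrogen on C6. It is a reduced 2-aryloxy-1,4-benzoquinone whose carbons map onto a four-carbon squarate piece (C1-C4) plus a two-carbon alkyne (C5, C6).
- Endgame, read backwards: cleave the ring-B methyl ether, reduce the quinone, and trace C3-Br and C5-Br to C3-H (enol-ether carbon) and C5-SiMe3 of a silylquinone.
- Key disconnection: the C4-C5 bond of ring A, opened to an enynyl ketene and then folded back to a 3-aryloxy-4-hydroxy-4-(silylethynyl)cyclobutenone.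
- The carbinol comes from lithium trimethylsilylacetylide and the aryl ester of semisquaric acid. The acid chloride derives from diisopropyl squarate; 2,3,5-tribromo-4-methoxyphenol derives from 2,6-dibromoanisole.
- Ring order: ring B is bought as a benzene and only decorated, and the four-membered ring is bought with the squarate. Ring A is the only ring made, in step 7.

Key step: step 7

Remark: the target has no stereocentre and no configurationally stable axis, so it is achiral. The carbinol centres of 6 and 13 are racemic and are erased later.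

**Step 1**
Reactants: 1 2,6-dibromoanisole (1,3-dibromo-2-methoxybenzene)
Product: 3 3,5-dibromo-4-methoxyphenol, via arylboronate 2 (not isolated)
Conditions: [Ir(OMe)(cod)]2 (1.5 mol %), dtbpy (3 mol %), B2pin2 (1.0 equiv), THF, 80 °C (sealed); evaporate; Oxone, acetone-H2O, rt
Reagents that add atoms: bis(pinacolato)diboron, CC1(C)OB(OC1(C)C)B1OC(C)(C)C(C)(C)O1 (Bpin of 2); potassium peroxymonosulfate (active part of Oxone), [K+].[O-]S(=O)(=O)OO (phenol O of 3)
Why: Sterically governed iridium-catalysed C-H borylation takes the only C-H of 1 with no ortho neighbour (para to OMe) and tolerates C-Br, and peroxide oxidation of the C-B bond (1,2-aryl shift from boron to oxygen) should give the phenol in the same flask.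

**Step 2**
Reactants: 3 3,5-dibromo-4-methoxyphenol
Product: 4 2,3,5-tribromo-4-methoxyphenol
Conditions: Br2 (1.0 equiv, slow addition), CH2Cl2, 0 °C
Reagents that add atoms: bromine, BrBr
Why: In this electrophilic aromatic bromination the hydroxyl directs ortho (para is blocked), the two ortho positions are equivalent, and the first bromine deactivates the ring enough for one equivalent to stop at the tribromide.

**Step 3**
Reactants: 5 diisopropyl squarate
Product: 7 3-isopropoxycyclobut-3-ene-1,2-dione, via hydroxycyclobutenone 6 (not isolated)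
Conditions: LiAlH(OtBu)3 (1.0 equiv), THF, -78 to -20 °C; aq HCl work-up; conc. HCl (cat.), CH2Cl2, rt
Reagents that add atoms: none
Why: The hindered alkoxyaluminium hydride adds 1,2 to one of the two equivalent carbonyls and stops there, and acid-catalysed allylic transposition of racemic 6 with loss of isopropanol (the standard squarate-to-cyclobutenedione sequence) erases the carbinol centre.

**Step 4**
Reactants: 7 3-isopropoxycyclobut-3-ene-1,2-dione
Product: 8 semisquaric acid (3-hydroxycyclobut-3-ene-1,2-dione)
Conditions: 6 M HCl, THF, 50 °C; evaporate to dryness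
Reagents that add atoms: water, O
Why: Acid hydrolysis of a vinylogous ester proceeds by addition-elimination of water at C3, and the strongly acidic, water-soluble product is recovered by evaporation rather than extraction.

**Step 5**
Reactants: 8 semisquaric acid; 4 2,3,5-tribromo-4-methoxyphenol
Product: 10 3-(2,3,5-tribromo-4-methoxyphenoxy)cyclobut-3-ene-1,2-dione, via semisquaric chloride 9 (not isolated)
Conditions: (COCl)2 (1.2 equiv), DMF (cat.), CH2Cl2, reflux; strip excess reagent at 0 °C; 4, 2,6-lutidine, CH2Cl2, -20 to 0 °C; non-aqueous filtration through silica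
Reagents that add atoms: oxalyl chloride, O=C(Cl)C(=O)Cl (Cl of 9 only; no reagent atom stays in 10)
Why: Vilsmeier-type activation turns the vinylogous acid into its chloride, and vinylogous acyl substitution (addition-elimination at C3) by the phenol oxygen forms the C2-O bond, since without a Lewis acid the deactivated ring B cannot be C-acylated.

**Step 6**
Reactants: 10 3-(2,3,5-tribromo-4-methoxyphenoxy)cyclobut-3-ene-1,2-dione; 11 trimethylsilylacetylene
Product: 13 4-hydroxy-3-(2,3,5-tribromo-4-methoxyphenoxy)-4-[(trimethylsilyl)ethynyl]cyclobut-2-en-1-one (racemic), via lithium trimethylsilylacetylide 12 (not isolated)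
Conditions: 11 (1.15 equiv), n-BuLi (1.05 equiv), THF, -78 °C; cannulate into 10, THF, -78 °C; sat. aq NH4Cl at -78 °C; use without delay
Reagents that add atoms: n-butyllithium, [Li]CCCC (Li of 12 only)
Why: This 1,2-addition of a lithium acetylide to a cyclobutenedione should occur at the carbonyl flanking the aryloxy carbon because the other carbonyl is tied up in the vinylogous ester ArO-C=C-C=O; the acetylide (no free n-BuLi) does not exchange with C-Br, and the new centre forms racemic and needs no control because step 7 destroys it.

**Step 7**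
Reactants: 13 4-hydroxy-3-(2,3,5-tribromo-4-methoxyphenoxy)-4-[(trimethylsilyl)ethynyl]cyclobut-2-en-1-one
Product: 16 2-(2,3,5-tribromo-4-methoxyphenoxy)-5-(trimethylsilyl)-1,4-benzoquinone, via enynyl ketene 14 (not isolated), via diradical 15 (not isolated)
Conditions: PhMe (0.01 M, degassed), 110 °C
Reagents that add atoms: none
Why: This is a Moore rearrangement of a 4-alkynyl-4-hydroxycyclobutenone, an isomerisation that keeps every atom of 13, here with an aryloxy group where an alkoxy group usually sits. Heat breaks the C1-C4 sigma bond of the cyclobutenone in a conrotatory 4-pi electrocyclic opening in which the donor hydroxyl turns outward, so the alkyne turns inward and lies cis to the ketene in (Z)-14. The ketene carbon (ring A C4) then bonds to the silicon-bearing alkyne terminus (C5) in a 6-endo-dig closure that makes ring A as the phenoxyl/sigma-aryl diradical 15, and passage of the hydroxyl hydrogen to the radical carbon C6 gives quinone 16. No stereocentre is created, and the racemic carbinol carbon of 13 becomes the C1 carbonyl carbon. The selectivity required is 6-endo over 5-exo closure (the latter would end in a 2-(silylmethylene)cyclopentene-1,3-dione); the alkyne carries no aryl or ester group able to conjugate with an exocyclic vinyl radical and only the six-membered path gains aromatic stabilisation, while the bulk of SiMe3 at the bond-forming carbon works against it, which is why this step heads the risk list. Positions follow from connectivity alone: OAr next to the former carbinol carbon (C2 beside C1), H on C3 and Si on C5.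

**Step 8**
Reactants: 16 2-(2,3,5-tribromo-4-methoxyphenoxy)-5-(trimethylsilyl)-1,4-benzoquinone
Product: 17 3,5-dibromo-2-(2,3,5-tribromo-4-methoxyphenoxy)-1,4-benzoquinone
Conditions: Br2 (2.1 equiv), NaHCO3 (solid), CH2Cl2, 0 °C to rt, dark
Reagents that add atoms: bromine, BrBr
Why: Two electrophilic addition-elimination events are expected, bromination of the enol-ether carbon C3 as in alkoxyquinones (loss of H) and ipso-bromodesilylation at C5 as in vinylsilanes and alpha-silyl enones (attack at C5 puts the charge beta to silicon and bromide removes SiMe3), while C6-H and the deactivated ring B lack such activation and the solid base keeps HBr from adding to the quinone or cleaving C-Si.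

**Step 9**
Reactants: 17 3,5-dibromo-2-(2,3,5-tribromo-4-methoxyphenoxy)-1,4-benzoquinone
Product: 18 3,5-dibromo-2-(2,3,5-tribromo-4-methoxyphenoxy)benzene-1,4-diol
Conditions: Na2S2O4, THF-H2O, rt
Reagents that add atoms: none
Why: Dithionite reduction of a quinone to its hydroquinone is fast two-electron transfer that outruns nucleophilic attack on the halogenated ring and leaves C-Br and the diaryl ether untouched.

**Step 10**
Reactants: 18 3,5-dibromo-2-(2,3,5-tribromo-4-methoxyphenoxy)benzene-1,4-diol
Product: 19 3,5-dibromo-2-(2,3,5-tribromo-4-hydroxyphenoxy)benzene-1,4-diol (target)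
Conditions: BBr3 (5 equiv), CH2Cl2, -78 °C to rt; H2O
Reagents that add atoms: none
Why: In this Lewis-acid ether cleavage boron binds the methoxy oxygen and bromide attacks the methyl carbon (SN2); the diaryl ether has no sp3 carbon to attack, and the excess reagent covers the two free hydroxyls, which return on hydrolysis.

**Compound list**
1 | 2,6-dibromoanisole | COc1c(Br)cccc1Br | starting material
2 | 2-(3,5-dibromo-4-methoxyphenyl)-4,4,5,5-tetramethyl-1,3,2-dioxaborolane | COc1c(Br)cc(cc1Br)B1OC(C)(C)C(C)(C)O1 | intermediate
3 | 3,5-dibromo-4-methoxyphenol | COc1c(Br)cc(O)cc1Br | intermediate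
4 | 2,3,5-tribromo-4-methoxyphenol | Oc1cc(Br)c(OC)c(Br)c1Br | intermediate
5 | diisopropyl squarate | CC(C)OC1=C(OC(C)C)C(=O)C1=O | starting material
6 | 4-hydroxy-2,3-diisopropoxycyclobut-2-en-1-one (racemic) | CC(C)OC1=C(OC(C)C)C(=O)C1O | intermediate
7 | 3-isopropoxycyclobut-3-ene-1,2-dione | CC(C)OC1=CC(=O)C1=O | intermediate
8 | semisquaric acid (3-hydroxycyclobut-3-ene-1,2-dione) | OC1=CC(=O)C1=O | intermediate
9 | semisquaric chloride (3-chlorocyclobut-3-ene-1,2-dione) | ClC1=CC(=O)C1=O | intermediate
10 | 3-(2,3,5-tribromo-4-methoxyphenoxy)cyclobut-3-ene-1,2-dione | COc1c(Br)cc(OC2=CC(=O)C2=O)c(Br)c1Br | intermediate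
11 | trimethylsilylacetylene | C#C[Si](C)(C)C | starting material
12 | lithium trimethylsilylacetylide | [Li]C#C[Si](C)(C)C | intermediate
13 | 4-hydroxy-3-(2,3,5-tribromo-4-methoxyphenoxy)-4-[(trimethylsilyl)ethynyl]cyclobut-2-en-1-one (racemic) | C[Si](C)(C)C#CC1(O)C(=O)C=C1Oc1cc(Br)c(OC)c(Br)c1Br | intermediate
14 | (Z)-4-hydroxy-3-(2,3,5-tribromo-4-methoxyphenoxy)-6-(trimethylsilyl)hexa-1,3-dien-5-yn-1-one (enynyl ketene) | O=C=C/C(Oc1cc(Br)c(OC)c(Br)c1Br)=C(\C#C[Si](C)(C)C)O | intermediate
15 | ring-A diradical (phenoxyl at C4-O, sigma-aryl radical at C6) | [O]c1cc(Oc2cc(Br)c(OC)c(Br)c2Br)c(O)[c]c1[Si](C)(C)C | intermediate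
16 | 2-(2,3,5-tribromo-4-methoxyphenoxy)-5-(trimethylsilyl)-1,4-benzoquinone | O=C1C=C([Si](C)(C)C)C(=O)C=C1Oc1cc(Br)c(OC)c(Br)c1Br | intermediate
17 | 3,5-dibromo-2-(2,3,5-tribromo-4-methoxyphenoxy)-1,4-benzoquinone | O=C1C=C(Br)C(=O)C(Br)=C1Oc1cc(Br)c(OC)c(Br)c1Br | intermediate
18 | 3,5-dibromo-2-(2,3,5-tribromo-4-methoxyphenoxy)benzene-1,4-diol | Oc1cc(Br)c(O)c(Br)c1Oc1cc(Br)c(OC)c(Br)c1Br | intermediate
19 | 3,5-dibromo-2-(2,3,5-tribromo-4-hydroxyphenoxy)benzene-1,4-diol | Oc1cc(Br)c(O)c(Br)c1Oc1cc(Br)c(O)c(Br)c1Br | target

**Step count**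
Total steps: 10. Longest linear sequence: 8 (steps 3-10 from 5; the ring-B branch, steps 1, 2 and 5-10, is equally long).

**Steps most likely to fail**

**Step 7.** The ketene may close onto the near alkyne carbon (five-membered mode, helped by the size of silicon). The carbinol may also shed its aryloxy group before the four-membered ring opens.

Fallback: ring A is bought as a quinone instead of being built.
- The fallback sets out from phenol 4, which is added (K2CO3, MeCN, 0 °C) to an excess of commercial 2,5-dibromo-1,4-benzoquinone F1.
- Addition-elimination at a bromine-bearing carbon should give 2-bromo-5-(2,3,5-tribromo-4-methoxyphenoxy)-1,4-benzoquinone F2, which already carries C5-Br.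
- Bromination of its enol-ether carbon C3 (Br2, NaHCO3, CH2Cl2) rejoins the route at 17.

**Step 8.** Several things may go wrong:
- the C5-C6 bromine adduct may lose HBr instead of the silyl bromide;
- bromide may add conjugately at C6;
- acid may remove silicon as a proton exchange;
- a third bromination may set in.

Fallback: the silicon-bromine exchange is moved from the quinone to an arene, where ipso-bromodesilylation is classical.
- The fallback sets out from 16. Reductive acetylation (Zn, Ac2O, NaOAc) should give 2-(2,3,5-tribromo-4-methoxyphenoxy)-5-(trimethylsilyl)benzene-1,4-diyl diacetate F3.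
- Br2 in CH2Cl2 replaces silicon, para to the aryloxy donor, to give 2-bromo-5-(2,3,5-tribromo-4-methoxyphenoxy)benzene-1,4-diyl diacetate F4.
- Methanolysis (K2CO3, degassed MeOH) frees 2-bromo-5-(2,3,5-tribromo-4-methoxyphenoxy)benzene-1,4-diol F5.
- Ag2O oxidation gives the bromoquinone F2 described above, and bromination at C3 alone rejoins the route at 17.

**Step 6.** Three things may go wrong:
- the aryloxy group is a good leaving group, so the acetylide may displace it by conjugate addition-elimination;
- its weak donation may erode the preference between the two carbonyls;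
- the carbinol may lose the phenol on work-up.

Fallback: the alkyne is brought in on the well-behaved alkyl ester and the aryl ether is made last.
- The fallback sets out from 7 and 12. The 1,2-addition should give 4-hydroxy-3-isopropoxy-4-[(trimethylsilyl)ethynyl]cyclobut-2-en-1-one F6.
- Thermolysis in toluene gives 2-isopropoxy-5-(trimethylsilyl)-1,4-benzoquinone F7.
- BCl3 dealkylation gives 2-hydroxy-5-(trimethylsilyl)-1,4-benzoquinone F8.
- Oxalyl chloride with catalytic DMF gives 2-chloro-5-(trimethylsilyl)-1,4-benzoquinone F9.
- Addition-elimination of 4 (K2CO3, MeCN, 0 °C) at the chlorine-bearing carbon rejoins the route at 16.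

**Further compounds**
F1 | step 7 | 2,5-dibromo-1,4-benzoquinone (purchased) | O=C1C=C(Br)C(=O)C=C1Br
F2 | step 7 | 2-bromo-5-(2,3,5-tribromo-4-methoxyphenoxy)-1,4-benzoquinone | O=C1C=C(Br)C(=O)C=C1Oc1cc(Br)c(OC)c(Br)c1Br
F3 | step 8 | 2-(2,3,5-tribromo-4-methoxyphenoxy)-5-(trimethylsilyl)benzene-1,4-diyl diacetate | CC(=O)Oc1cc([Si](C)(C)C)c(OC(C)=O)cc1Oc1cc(Br)c(OC)c(Br)c1Br
F4 | step 8 | 2-bromo-5-(2,3,5-tribromo-4-methoxyphenoxy)benzene-1,4-diyl diacetate | CC(=O)Oc1cc(Br)c(OC(C)=O)cc1Oc1cc(Br)c(OC)c(Br)c1Br
F5 | step 8 | 2-bromo-5-(2,3,5-tribromo-4-methoxyphenoxy)benzene-1,4-diol | Oc1cc(Br)c(O)cc1Oc1cc(Br)c(OC)c(Br)c1Br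
F6 | step 6 | 4-hydroxy-3-isopropoxy-4-[(trimethylsilyl)ethynyl]cyclobut-2-en-1-one (racemic) | CC(C)OC1=CC(=O)C1(O)C#C[Si](C)(C)C
F7 | step 6 | 2-isopropoxy-5-(trimethylsilyl)-1,4-benzoquinone | CC(C)OC1=CC(=O)C([Si](C)(C)C)=CC1=O
F8 | step 6 | 2-hydroxy-5-(trimethylsilyl)-1,4-benzoquinone | OC1=CC(=O)C([Si](C)(C)C)=CC1=O
F9 | step 6 | 2-chloro-5-(trimethylsilyl)-1,4-benzoquinone | ClC1=CC(=O)C([Si](C)(C)C)=CC1=O
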